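The cyclohexane (C1 quaternary, C2 bearing the hydroxypropyl chain, C3 isopropylidene-substituted, C6 methyl-bearing) is closed last, at the C5–C6 bond. The key step exploits the fact that the exocyclic C3=CMe2 alkene is homoallylic to C5: hydrogen-atom transfer to a 1-isopropenylcyclopropane gives a cyclopropylcarbinyl radical whose strain-driven opening creates the tetrasubstituted alkene and a C5 radical, which closes 6-exo onto a vinyl group and leaves the C6 methyl, its configuration fixed by allylic strain. In the open-chain precursor C3, C4 and C5 form the cyclopropane; C1 and C2 are set by an enantioselective Ireland–Claisen rearrangement. Isofraxidin is attached at the end.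

Key step: step 11

Remark: the sense of asymmetric induction of the (S,S)-diazaborolidine controller in step 5 is assumed by analogy with simpler allyl esters; if it proves opposite, the (R,R)-controller is used with no other change.

Abbreviations: TBS = tert-butyldimethylsilyl, TBDPS = tert-butyldiphenylsilyl.

Step 1
Reactants: 1 1-(TBS-oxy)propan-2-one
Product: 2 ethyl (2E)-4-(TBS-oxy)-3-methylbut-2-enoate
Conditions: (EtO)2P(O)CH2CO2Et, NaH, THF, 0 °C to rt; the minor Z isomer is removed by chromatography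
Reagents that add atoms: triethyl phosphonoacetate, CCOC(=O)CP(=O)(OCC)OCC
Why: Horner–Wadsworth–Emmons olefination of the ketone should place the ester trans to the larger silyloxymethyl group and so give mainly the E enoate.

Step 2
Reactants: 2 ethyl (2E)-4-(TBS-oxy)-3-methylbut-2-enoate
Product: 3 (2E)-4-(TBS-oxy)-3-methylbut-2-en-1-ol
Conditions: iBu2AlH (2.2 equiv), CH2Cl2, −78 °C; Rochelle salt work-up
Reagents that add atoms: none
Why: 1,2-reduction of the enoate with diisobutylaluminium hydride should give the allylic alcohol without change of alkene geometry or loss of the silyl ether.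

Step 3
Reactants: 4 δ-valerolactone
Product: 7 5-(TBDPS-oxy)pentanoic acid, via sodium 5-hydroxypentanoate 5 (not isolated), via bis-silylated ester 6 (not isolated)
Conditions: NaOH, H2O/MeOH, rt, then evaporation; tBuPh2SiCl (2.2 equiv), imidazole, DMF, rt; K2CO3 (cat.), MeOH/THF/H2O, rt, then citric acid
Reagents that add atoms: sodium hydroxide, [Na+].[OH-]; tert-butyl(chloro)diphenylsilane, CC(C)(C)[Si](Cl)(c1ccccc1)c1ccccc1
Why: Lactone saponification, silylation of both oxygens and selective hydrolysis of the labile silyl ester is a standard route to ω-silyloxy acids.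

Step 4
Reactants: 3 (2E)-4-(TBS-oxy)-3-methylbut-2-en-1-ol; 7 5-(TBDPS-oxy)pentanoic acid
Product: 8 (2E)-4-(TBS-oxy)-3-methylbut-2-en-1-yl 5-(TBDPS-oxy)pentanoate
Conditions: DCC, DMAP (cat.), CH2Cl2, 0 °C to rt
Reagents that add atoms: none
Why: Steglich esterification of an unhindered primary allylic alcohol should proceed without allylic transposition.

Step 5
Reactants: 8 (2E)-4-(TBS-oxy)-3-methylbut-2-en-1-yl 5-(TBDPS-oxy)pentanoate
Product: 10 (2S,3R)-2-[3-(TBDPS-oxy)propyl]-3-[(TBS-oxy)methyl]-3-methylpent-4-enoic acid, via boron ketene acetal 9 (not isolated)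
Conditions: (S,S)-bromoborane controller [made in the flask from BBr3 and (S,S)-N,N'-bis{[3,5-bis(trifluoromethyl)phenyl]sulfonyl}-1,2-diphenylethane-1,2-diamine, CH2Cl2, then evacuation], iPr2NEt, CH2Cl2, −78 °C, then 4 °C; aqueous work-up with recovery of the bis-sulfonamide
Reagents that add atoms: none
Why: Enantioselective boron-enolate Ireland–Claisen rearrangement: the Z(O)-boron ketene acetal and the E-alkene should pass through a chair transition state with the side chain and the CH2OTBS group both equatorial, which gives the 2,3-syn relationship, while the C2-symmetric controller differentiates the enolate faces and so fixes C2 as S and the quaternary C3 as R.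

Step 6
Reactants: 10 (2S,3R)-2-[3-(TBDPS-oxy)propyl]-3-[(TBS-oxy)methyl]-3-methylpent-4-enoic acid
Product: 11 (3S,4R)-3-[3-(TBDPS-oxy)propyl]-4-[(TBS-oxy)methyl]-4-methylhex-5-en-2-one
Conditions: MeLi (2.2 equiv), Et2O, 0 °C to rt; inverse quench into cold aqueous NH4Cl
Reagents that add atoms: methyllithium, [Li]C
Why: Addition of methyllithium to the lithium carboxylate should stop at the dilithium gem-diolate and release the methyl ketone only on quench (acid-to-methyl-ketone conversion), leaving the hindered α-stereocentre untouched.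

Step 7
Reactants: 11 (3S,4R)-3-[3-(TBDPS-oxy)propyl]-4-[(TBS-oxy)methyl]-4-methylhex-5-en-2-one
Product: 13 (3S,4R)-3-[3-(TBDPS-oxy)propyl]-4-[(TBS-oxy)methyl]-4-methylhexa-1,5-dien-2-yl trifluoromethanesulfonate, via potassium enolate 12 (not isolated)
Conditions: KN(SiMe3)2, THF, −78 °C; then PhNTf2, −78 to 0 °C
Reagents that add atoms: N-phenylbis(trifluoromethanesulfonimide), O=S(=O)(N(c1ccccc1)S(=O)(=O)C(F)(F)F)C(F)(F)F
Why: Kinetic deprotonation should occur at the methyl group, because the other α-hydrogen is tertiary and flanked by a quaternary carbon, and O-triflation of this enolate gives the terminal enol triflate.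

Step 8
Reactants: 13 (3S,4R)-3-[3-(TBDPS-oxy)propyl]-4-[(TBS-oxy)methyl]-4-methylhexa-1,5-dien-2-yl trifluoromethanesulfonate
Product: 15 (4S,5R)-4-[3-(TBDPS-oxy)propyl]-5-[(TBS-oxy)methyl]-5-methyl-3-methylidenehept-6-en-2-one, via 2-ethoxydiene 14 (not isolated)
Conditions: Bu3Sn[C(OEt)=CH2], Pd(PPh3)4 (5 mol %), LiCl, THF, 65 °C; then 0.5 M HCl, THF, 0 °C, short contact
Reagents that add atoms: tributyl(1-ethoxyvinyl)stannane, CCCC[Sn](CCCC)(CCCC)C(=C)OCC; water, O
Why: Stille cross-coupling of the enol triflate with the α-ethoxyvinylstannane, followed by mild hydrolysis of the enol ether, should give the α-substituted methyl vinyl ketone while the silyl ethers survive.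

Step 9
Reactants: 15 (4S,5R)-4-[3-(TBDPS-oxy)propyl]-5-[(TBS-oxy)methyl]-5-methyl-3-methylidenehept-6-en-2-one
Product: 16 1-{1-[(3R,4S)-7-(TBDPS-oxy)-3-[(TBS-oxy)methyl]-3-methylhept-1-en-4-yl]cyclopropyl}ethan-1-one
Conditions: Me3S(O)I, NaH, DMSO, rt (ylide pre-formed); enone added at 0 °C, then rt
Reagents that add atoms: trimethylsulfoxonium iodide, C[S+](C)(C)=O.[I-]
Why: Corey–Chaykovsky cyclopropanation: conjugate addition of the sulfoxonium ylide to the unhindered CH2 terminus of the enone and 3-exo-tet closure at the α-carbon should build the 1,1-disubstituted cyclopropane without touching the isolated vinyl group.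

Step 10
Reactants: 16 1-{1-[(3R,4S)-7-(TBDPS-oxy)-3-[(TBS-oxy)methyl]-3-methylhept-1-en-4-yl]cyclopropyl}ethan-1-one
Product: 17 (3R,4R)-7-(TBDPS-oxy)-3-[(TBS-oxy)methyl]-3-methyl-4-[1-(prop-1-en-2-yl)cyclopropyl]hept-1-ene
Conditions: Ph3PCH3Br, KOtBu, THF, 0 to 50 °C
Reagents that add atoms: methyltriphenylphosphonium bromide, C[P+](c1ccccc1)(c1ccccc1)c1ccccc1.[Br-]
Why: Wittig methylenation of the cyclopropyl methyl ketone, which has no α-hydrogen on the ring side, should install the isopropenyl group without epimerisation.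

Step 11
Reactants: 17 (3R,4R)-7-(TBDPS-oxy)-3-[(TBS-oxy)methyl]-3-methyl-4-[1-(prop-1-en-2-yl)cyclopropyl]hept-1-ene
Product: 18 tert-butyl{[(1R,2R,6R)-2-[3-(TBDPS-oxy)propyl]-1,6-dimethyl-3-(propan-2-ylidene)cyclohexyl]methoxy}dimethylsilane
Conditions: Mn(dpm)3 (10 mol %; dpm = 2,2,6,6-tetramethylheptane-3,5-dionate), PhSiH3 (1.2 equiv, slow addition), tBuOOH (1.5 equiv), iPrOH/CH2Cl2 (0.01 M), rt, argon
Reagents that add atoms: none
Why: Proposed new method: hydrogen-atom transfer from the manganese hydride to the CH2 of the isopropenyl group should give a tertiary cyclopropylcarbinyl radical, whose strain-driven ring opening forms the tetrasubstituted C3=CMe2 alkene and a primary radical at C5; this radical adds to the internal carbon of the vinyl group (forming C5–C6), and the exocyclic primary radical takes up a second hydrogen atom to become the C6 methyl group. The closest known reaction types are metal-hydride hydrogen-atom-transfer (Mukaiyama-type) hydrogenation and reductive radical cyclisation of dienes, the ring opening of vinylcyclopropanes seen under such conditions, and tin-hydride cascades in which a cyclopropylcarbinyl radical opens and then cyclises; their combination on an isopropenylcyclopropane is not established. The cyclohexane closes in the 6-exo-trig mode, helped by the quaternary C1 in the tether, in preference to 7-endo attack on the terminal CH2. The only new stereocentre, C6, should be set in a chair-like transition state in which 1,3-allylic strain with the just-formed isopropylidene forces the C2 side chain axial, so that the vinyl CH2 must be equatorial to avoid a 1,3-diaxial clash, which places the C6 methyl trans to the C2 chain and cis to the CH2O group (6R). The step needs hydrogen-atom transfer to the 1,1-disubstituted alkene in preference to the monosubstituted vinyl group, secured by the more stable tertiary radical, and cyclisation faster than reduction of the open-chain radical, secured by high dilution and slow addition of the silane; the hindered tetrasubstituted alkene of the product should not react further.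

Step 12
Reactants: 18 tert-butyl{[(1R,2R,6R)-2-[3-(TBDPS-oxy)propyl]-1,6-dimethyl-3-(propan-2-ylidene)cyclohexyl]methoxy}dimethylsilane
Product: 19 [(1R,2R,6R)-2-[3-(TBDPS-oxy)propyl]-1,6-dimethyl-3-(propan-2-ylidene)cyclohexyl]methanol
Conditions: pyridinium p-toluenesulfonate (0.3 equiv), MeOH, 40 °C
Reagents that add atoms: none
Why: Acid-catalysed methanolysis (selective desilylation) should cleave the TBS ether while the far more acid-stable TBDPS ether and the tetrasubstituted alkene survive the weak acid.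

Step 13
Reactants: 19 [(1R,2R,6R)-2-[3-(TBDPS-oxy)propyl]-1,6-dimethyl-3-(propan-2-ylidene)cyclohexyl]methanol; 20 isofraxidin (7-hydroxy-6,8-dimethoxy-2H-chromen-2-one)
Product: 21 7-{[(1R,2R,6R)-2-[3-(TBDPS-oxy)propyl]-1,6-dimethyl-3-(propan-2-ylidene)cyclohexyl]methoxy}-6,8-dimethoxy-2H-chromen-2-one
Conditions: Bu3P=CHCN (1.5 equiv), toluene, 110 °C, sealed tube
Reagents that add atoms: none
Why: Mitsunobu-type etherification with cyanomethylenetributylphosphorane: the acidic 7-hydroxycoumarin protonates the ylide and its phenoxide displaces the alkoxyphosphonium at the neopentyl CH2, which cannot eliminate, the high temperature compensating for the slow SN2 step.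

Step 14
Reactants: 21 7-{[(1R,2R,6R)-2-[3-(TBDPS-oxy)propyl]-1,6-dimethyl-3-(propan-2-ylidene)cyclohexyl]methoxy}-6,8-dimethoxy-2H-chromen-2-one
Product: 22 7-{[(1R,2R,6R)-2-(3-hydroxypropyl)-1,6-dimethyl-3-(propan-2-ylidene)cyclohexyl]methoxy}-6,8-dimethoxy-2H-chromen-2-one (CNP0311605.1)
Conditions: HF·pyridine, pyridine/THF, 0 °C to rt
Reagents that add atoms: none
Why: Fluoride-mediated desilylation under buffered, non-basic conditions should free the primary alcohol and leave the coumarin lactone and the tetrasubstituted alkene intact.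

Compound list
1 | 1-[(tert-butyldimethylsilyl)oxy]propan-2-one | CC(=O)CO[Si](C)(C)C(C)(C)C | starting material
2 | ethyl (2E)-4-[(tert-butyldimethylsilyl)oxy]-3-methylbut-2-enoate | CCOC(=O)/C=C(\C)CO[Si](C)(C)C(C)(C)C | intermediate
3 | (2E)-4-[(tert-butyldimethylsilyl)oxy]-3-methylbut-2-en-1-ol | OC/C=C(\C)CO[Si](C)(C)C(C)(C)C | intermediate
4 | δ-valerolactone (oxan-2-one) | O=C1CCCCO1 | starting material
5 | sodium 5-hydroxypentanoate | [Na+].[O-]C(=O)CCCCO | intermediate (not isolated)
6 | tert-butyldiphenylsilyl 5-[(tert-butyldiphenylsilyl)oxy]pentanoate | CC(C)(C)[Si](OC(=O)CCCCO[Si](c1ccccc1)(c1ccccc1)C(C)(C)C)(c1ccccc1)c1ccccc1 | intermediate (not isolated)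
7 | 5-[(tert-butyldiphenylsilyl)oxy]pentanoic acid | OC(=O)CCCCO[Si](c1ccccc1)(c1ccccc1)C(C)(C)C | intermediate
8 | (2E)-4-[(tert-butyldimethylsilyl)oxy]-3-methylbut-2-en-1-yl 5-[(tert-butyldiphenylsilyl)oxy]pentanoate | CC(C)(C)[Si](C)(C)OC/C(C)=C/COC(=O)CCCCO[Si](c1ccccc1)(c1ccccc1)C(C)(C)C | intermediate
9 | Z(O)-boron ketene acetal of 8 (alkyl chain cis to O–B) carrying the (4S,5S)-4,5-diphenyl-1,3-bis{[3,5-bis(trifluoromethyl)phenyl]sulfonyl}-1,3,2-diazaborolidin-2-yl group on oxygen | CC(C)(C)[Si](C)(C)OC/C(C)=C/CO/C(OB1N(S(=O)(=O)c2cc(cc(c2)C(F)(F)F)C(F)(F)F)[C@@H](c2ccccc2)[C@H](c2ccccc2)N1S(=O)(=O)c1cc(cc(c1)C(F)(F)F)C(F)(F)F)=C/CCCO[Si](c1ccccc1)(c1ccccc1)C(C)(C)C | intermediate (not isolated)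
10 | (2S,3R)-2-{3-[(tert-butyldiphenylsilyl)oxy]propyl}-3-{[(tert-butyldimethylsilyl)oxy]methyl}-3-methylpent-4-enoic acid | C=C[C@@](C)(CO[Si](C)(C)C(C)(C)C)[C@H](CCCO[Si](c1ccccc1)(c1ccccc1)C(C)(C)C)C(=O)O | intermediate
11 | (3S,4R)-3-{3-[(tert-butyldiphenylsilyl)oxy]propyl}-4-{[(tert-butyldimethylsilyl)oxy]methyl}-4-methylhex-5-en-2-one | C=C[C@@](C)(CO[Si](C)(C)C(C)(C)C)[C@H](CCCO[Si](c1ccccc1)(c1ccccc1)C(C)(C)C)C(C)=O | intermediate
12 | potassium (3S,4R)-3-{3-[(tert-butyldiphenylsilyl)oxy]propyl}-4-{[(tert-butyldimethylsilyl)oxy]methyl}-4-methylhexa-1,5-dien-2-olate | C=C[C@@](C)(CO[Si](C)(C)C(C)(C)C)[C@H](CCCO[Si](c1ccccc1)(c1ccccc1)C(C)(C)C)C(=C)[O-].[K+] | intermediate (not isolated)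
13 | (3S,4R)-3-{3-[(tert-butyldiphenylsilyl)oxy]propyl}-4-{[(tert-butyldimethylsilyl)oxy]methyl}-4-methylhexa-1,5-dien-2-yl trifluoromethanesulfonate | C=C[C@@](C)(CO[Si](C)(C)C(C)(C)C)[C@H](CCCO[Si](c1ccccc1)(c1ccccc1)C(C)(C)C)C(=C)OS(=O)(=O)C(F)(F)F | intermediate
14 | (4S,5R)-4-{3-[(tert-butyldiphenylsilyl)oxy]propyl}-5-{[(tert-butyldimethylsilyl)oxy]methyl}-2-ethoxy-5-methyl-3-methylidenehepta-1,6-diene | C=C[C@@](C)(CO[Si](C)(C)C(C)(C)C)[C@H](CCCO[Si](c1ccccc1)(c1ccccc1)C(C)(C)C)C(=C)C(=C)OCC | intermediate (not isolated)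
15 | (4S,5R)-4-{3-[(tert-butyldiphenylsilyl)oxy]propyl}-5-{[(tert-butyldimethylsilyl)oxy]methyl}-5-methyl-3-methylidenehept-6-en-2-one | C=C[C@@](C)(CO[Si](C)(C)C(C)(C)C)[C@H](CCCO[Si](c1ccccc1)(c1ccccc1)C(C)(C)C)C(=C)C(C)=O | intermediate
16 | 1-{1-[(3R,4S)-7-[(tert-butyldiphenylsilyl)oxy]-3-{[(tert-butyldimethylsilyl)oxy]methyl}-3-methylhept-1-en-4-yl]cyclopropyl}ethan-1-one | C=C[C@@](C)(CO[Si](C)(C)C(C)(C)C)[C@H](CCCO[Si](c1ccccc1)(c1ccccc1)C(C)(C)C)C1(CC1)C(C)=O | intermediate
17 | (3R,4R)-7-[(tert-butyldiphenylsilyl)oxy]-3-{[(tert-butyldimethylsilyl)oxy]methyl}-3-methyl-4-[1-(prop-1-en-2-yl)cyclopropyl]hept-1-ene | C=C[C@@](C)(CO[Si](C)(C)C(C)(C)C)[C@H](CCCO[Si](c1ccccc1)(c1ccccc1)C(C)(C)C)C1(CC1)C(C)=C | intermediate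
18 | tert-butyl{[(1R,2R,6R)-2-{3-[(tert-butyldiphenylsilyl)oxy]propyl}-1,6-dimethyl-3-(propan-2-ylidene)cyclohexyl]methoxy}dimethylsilane | CC(C)(C)[Si](C)(C)OC[C@]1(C)[C@H](C)CCC(=C(C)C)[C@H]1CCCO[Si](c1ccccc1)(c1ccccc1)C(C)(C)C | intermediate
19 | [(1R,2R,6R)-2-{3-[(tert-butyldiphenylsilyl)oxy]propyl}-1,6-dimethyl-3-(propan-2-ylidene)cyclohexyl]methanol | OC[C@]1(C)[C@H](C)CCC(=C(C)C)[C@H]1CCCO[Si](c1ccccc1)(c1ccccc1)C(C)(C)C | intermediate
20 | isofraxidin (7-hydroxy-6,8-dimethoxy-2H-chromen-2-one) | COc1cc2ccc(=O)oc2c(OC)c1O | starting material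
21 | 7-{[(1R,2R,6R)-2-{3-[(tert-butyldiphenylsilyl)oxy]propyl}-1,6-dimethyl-3-(propan-2-ylidene)cyclohexyl]methoxy}-6,8-dimethoxy-2H-chromen-2-one | COc1cc2ccc(=O)oc2c(OC)c1OC[C@]1(C)[C@H](C)CCC(=C(C)C)[C@H]1CCCO[Si](c1ccccc1)(c1ccccc1)C(C)(C)C | intermediate
22 | 7-{[(1R,2R,6R)-2-(3-hydroxypropyl)-1,6-dimethyl-3-(propan-2-ylidene)cyclohexyl]methoxy}-6,8-dimethoxy-2H-chromen-2-one | COc1cc2ccc(=O)oc2c(OC)c1OC[C@]1(C)[C@H](C)CCC(=C(C)C)[C@H]1CCCO | target

Total step count: 14. Longest linear sequence: 13 steps (1 to 22 through steps 1, 2 and 4 to 14); step 3 is a one-step side branch.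

Steps most likely to fail

Step 11 (key step). The ring-opened primary radical may be reduced before it closes, hydrogen-atom transfer may go to the vinyl group instead of the isopropenyl group, or a 1,5-hydrogen shift from an allylic methyl group may drain the radical. The fallback uses known chemistry and sets out from ketone 16. Addition of MeMgBr (THF, 0 °C) gives the tertiary cyclopropylcarbinol F1. MgI2 etherate (Et2O/toluene, rt) then effects the cyclopropylcarbinyl-to-homoallyl (Julia-type) rearrangement to the homoallylic iodide F2, in which the tetrasubstituted alkene is already in place. Bu3SnH with azobisisobutyronitrile (slow addition, benzene, 80 °C) closes the ring by 6-exo-trig radical cyclisation under the same conformational control, and the route is rejoined at 18.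

Step 13. The SN2 displacement at the neopentyl CH2 by the di-ortho-substituted phenoxide may be too slow, so that the phosphorane is consumed unproductively. The fallback sets out from alcohol 19 and replaces the redox condensation by a two-step Williamson etherification through a small, highly nucleofugal leaving group. Tf2O with 2,6-lutidine (CH2Cl2, −78 °C) gives the neopentyl triflate F3, which is displaced by the caesium phenoxide of 20 (Cs2CO3, DMF, rt to 50 °C); the route is rejoined at 21.

Step 5. Enolisation or rearrangement of the hindered ester may be incomplete at the low temperature required, or the controller may discriminate the enolate faces insufficiently. The fallback sets out from ester 8 and replaces reagent control by rearrangement to the racemate and resolution. Classical Ireland–Claisen rearrangement (LDA, THF/DMPU, tBuMe2SiCl, −78 °C to rt) through the Z-configured silyl ketene acetal F4 gives, after hydrolytic work-up, the racemic syn acid F5. Classical resolution through the 1-phenylethylammonium salt F6 (crystallisation, then acidification) returns acid 10; the amine enantiomer that gives the less soluble salt with 10 is used.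

Further compounds
F1 | step 11 | 2-{1-[(3R,4S)-7-[(tert-butyldiphenylsilyl)oxy]-3-{[(tert-butyldimethylsilyl)oxy]methyl}-3-methylhept-1-en-4-yl]cyclopropyl}propan-2-ol | C=C[C@@](C)(CO[Si](C)(C)C(C)(C)C)[C@H](CCCO[Si](c1ccccc1)(c1ccccc1)C(C)(C)C)C1(CC1)C(C)(C)O
F2 | step 11 | (3R,4R)-7-[(tert-butyldiphenylsilyl)oxy]-3-{[(tert-butyldimethylsilyl)oxy]methyl}-4-(5-iodo-2-methylpent-2-en-3-yl)-3-methylhept-1-ene | C=C[C@@](C)(CO[Si](C)(C)C(C)(C)C)[C@H](CCCO[Si](c1ccccc1)(c1ccccc1)C(C)(C)C)C(CCI)=C(C)C
F3 | step 13 | [(1R,2R,6R)-2-{3-[(tert-butyldiphenylsilyl)oxy]propyl}-1,6-dimethyl-3-(propan-2-ylidene)cyclohexyl]methyl trifluoromethanesulfonate | O=S(=O)(OC[C@]1(C)[C@H](C)CCC(=C(C)C)[C@H]1CCCO[Si](c1ccccc1)(c1ccccc1)C(C)(C)C)C(F)(F)F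
F4 | step 5 | Z-configured tert-butyldimethylsilyl ketene acetal of ester 8 (alkyl chain cis to O–Si) | CC(C)(C)[Si](C)(C)OC/C(C)=C/CO/C(O[Si](C)(C)C(C)(C)C)=C/CCCO[Si](c1ccccc1)(c1ccccc1)C(C)(C)C
F5 | step 5 | rac-(2S*,3R*)-2-{3-[(tert-butyldiphenylsilyl)oxy]propyl}-3-{[(tert-butyldimethylsilyl)oxy]methyl}-3-methylpent-4-enoic acid | C=CC(C)(CO[Si](C)(C)C(C)(C)C)C(CCCO[Si](c1ccccc1)(c1ccccc1)C(C)(C)C)C(=O)O
F6 | step 5 | 1-phenylethylammonium (2S,3R)-2-{3-[(tert-butyldiphenylsilyl)oxy]propyl}-3-{[(tert-butyldimethylsilyl)oxy]methyl}-3-methylpent-4-enoate (the structure does not show the hand of the amine) | C=C[C@@](C)(CO[Si](C)(C)C(C)(C)C)[C@H](CCCO[Si](c1ccccc1)(c1ccccc1)C(C)(C)C)C(=O)[O-].CC([NH3+])c1ccccc1
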